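## Retrosynthetic overview

1. The target comes from its bis(O‑benzyl) ether; both phenols are unmasked in the last step.
2. The butyrolactone, the only ring made, comes from the acyclic (2E,3R)‑2‑arylidene‑3‑benzylbutane‑1,4‑diol by dehydrogenative lactonization through the hydroxy enal and the lactol. This is the chemical counterpart of the secoisolariciresinol → matairesinol dehydrogenase step; the allylic CH2OH is the one oxidized, so the C=O lands next to the arylidene.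
3. The diol comes from an N‑acyloxazolidinone/methyl ester by exhaustive hydride reduction; the single stereocenter comes from Evans alkylation of the β,γ‑unsaturated imide with O‑benzylvanillyl bromide (α‑attack on the dienolate).
4. The imide comes from the (E)‑Stobbe half‑ester of O‑benzylsyringaldehyde and dimethyl succinate, which supplies the whole C4 backbone and the (E)‑arylidene in one step.
5. Ring order: no ring until step 6, where the lactone is closed oxidatively on the fully assembled skeleton.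

Assumption: 4‑(benzyloxy)‑3,5‑dimethoxybenzaldehyde and [4‑(benzyloxy)‑3‑methoxyphenyl]methanol are bought as catalogue chemicals (each is otherwise one benzylation from syringaldehyde or vanillyl alcohol).

## Route

Step 1
Reactants: 1 4‑(benzyloxy)‑3,5‑dimethoxybenzaldehyde; 2 dimethyl succinate
Product: 4 (3E)‑4‑[4‑(benzyloxy)‑3,5‑dimethoxyphenyl]‑3‑(methoxycarbonyl)but‑3‑enoic acid, via Stobbe lactone 3 (not isolated)
Conditions: NaOMe (2 equiv), MeOH, reflux; then aq HCl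
Reagents that add atoms: none
Why: Stobbe condensation, in which the succinate enolate adds to the aldehyde, the aldolate closes to paraconic ester 3 and base‑induced E1cB ring opening leaves the free acid on the CH2 arm and the aryl group trans to the retained ester, the (E) isomer being the normal outcome with aromatic aldehydes.

Step 2
Reactants: 4 (3E)‑4‑[4‑(benzyloxy)‑3,5‑dimethoxyphenyl]‑3‑(methoxycarbonyl)but‑3‑enoic acid; 5 (R)‑4‑benzyl‑1,3‑oxazolidin‑2‑one
Product: 7 methyl (2E)‑2‑[4‑(benzyloxy)‑3,5‑dimethoxybenzylidene]‑4‑[(4R)‑4‑benzyl‑2‑oxo‑1,3‑oxazolidin‑3‑yl]‑4‑oxobutanoate, via mixed pivalic anhydride 6 (not isolated)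
Conditions: PivCl, Et3N, THF, −20 °C; then 5, LiCl, −20 °C to rt
Reagents that add atoms: pivaloyl chloride CC(C)(C)C(Cl)=O (its acyl group is present in intermediate 6 only)
Why: Mixed‑anhydride N‑acylation of an Evans oxazolidinone under the mild Et3N/LiCl protocol, in which the oxazolidinone attacks the less hindered substrate carbonyl of 6 and no strong base touches the enoate, so the (E) alkene is kept.

Step 3
Reactants: 8 [4‑(benzyloxy)‑3‑methoxyphenyl]methanol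
Product: 9 1‑(benzyloxy)‑4‑(bromomethyl)‑2‑methoxybenzene
Conditions: PBr3 (0.4 equiv), Et2O, 0 °C
Reagents that add atoms: phosphorus tribromide BrP(Br)Br
Why: Alcohol‑to‑bromide substitution (bromide displaces the bromophosphite leaving group) is fast at 0 °C for an electron‑rich benzylic alcohol and leaves the aryl benzyl ether untouched.

Step 4
Reactants: 7 methyl (2E)‑2‑[4‑(benzyloxy)‑3,5‑dimethoxybenzylidene]‑4‑[(4R)‑4‑benzyl‑2‑oxo‑1,3‑oxazolidin‑3‑yl]‑4‑oxobutanoate; 9 1‑(benzyloxy)‑4‑(bromomethyl)‑2‑methoxybenzene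
Product: 11 methyl (2E,3R)‑2‑[4‑(benzyloxy)‑3,5‑dimethoxybenzylidene]‑3‑[4‑(benzyloxy)‑3‑methoxybenzyl]‑4‑[(4R)‑4‑benzyl‑2‑oxo‑1,3‑oxazolidin‑3‑yl]‑4‑oxobutanoate, via (Z)‑enolate 10 (not isolated)
Conditions: NaN(SiMe3)2, THF, −78 °C; then 9, −78 to −40 °C
Reagents that add atoms: sodium bis(trimethylsilyl)amide NaN(SiMe3)2 C[Si](C)(C)[N-][Si](C)(C)C.[Na+] (its sodium is present in intermediate 10 only)
Why: Evans asymmetric alkylation, in which the Na‑chelated (Z)‑enolate 10 reacts with the benzylic bromide at its α carbon (kinetic α‑selectivity of the dienolate) on the face opposite the 4‑benzyl group of the (R)‑auxiliary, which sets the new stereocenter as (R), while the arylidene geometry is not disturbed at −78 °C.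

Step 5
Reactants: 11 methyl (2E,3R)‑2‑[4‑(benzyloxy)‑3,5‑dimethoxybenzylidene]‑3‑[4‑(benzyloxy)‑3‑methoxybenzyl]‑4‑[(4R)‑4‑benzyl‑2‑oxo‑1,3‑oxazolidin‑3‑yl]‑4‑oxobutanoate
Product: 12 (2E,3R)‑2‑[4‑(benzyloxy)‑3,5‑dimethoxybenzylidene]‑3‑[4‑(benzyloxy)‑3‑methoxybenzyl]butane‑1,4‑diol
Conditions: LiAlH4, THF, −10 to 0 °C; then H2O, aq NaOH
Reagents that add atoms: none
Why: Hydride reduction with LiAlH4 cleaves the imide reductively to the primary alcohol (auxiliary released intact) and reduces the hindered trisubstituted enoate 1,2 to the allylic alcohol, so both termini reach the diol level in one operation without touching the stereocenter, the alkene or the benzyl ethers.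

Step 6
Reactants: 12 (2E,3R)‑2‑[4‑(benzyloxy)‑3,5‑dimethoxybenzylidene]‑3‑[4‑(benzyloxy)‑3‑methoxybenzyl]butane‑1,4‑diol
Product: 15 (3E,4R)‑3‑[4‑(benzyloxy)‑3,5‑dimethoxybenzylidene]‑4‑[4‑(benzyloxy)‑3‑methoxybenzyl]dihydrofuran‑2(3H)‑one, via hydroxy enal 13 (not isolated), via lactol 14 (not isolated)
Conditions: activated MnO2 (20 equiv), CH2Cl2, rt
Reagents that add atoms: none
Why: Dehydrogenative lactonization of an unprotected 1,4‑diol in the manner of secoisolariciresinol dehydrogenase, in which MnO2 oxidizes only the allylic (cinnamyl‑type) carbinol to enal 13, the saturated CH2OH adds to it to give lactol 14 and this allylic lactol is oxidized again to the lactone, so the carbonyl ends up next to the arylidene and the stereocenter, never α to a carbonyl on this path, cannot epimerize.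

Step 7
Reactants: 15 (3E,4R)‑3‑[4‑(benzyloxy)‑3,5‑dimethoxybenzylidene]‑4‑[4‑(benzyloxy)‑3‑methoxybenzyl]dihydrofuran‑2(3H)‑one
Product: 16 (3E,4R)‑3‑(4‑hydroxy‑3,5‑dimethoxybenzylidene)‑4‑(4‑hydroxy‑3‑methoxybenzyl)dihydrofuran‑2(3H)‑one
Conditions: BCl3, C6HMe5, CH2Cl2, −78 °C; then H2O
Reagents that add atoms: none
Why: Lewis‑acid O‑debenzylation with BCl3 and pentamethylbenzene as a non‑basic benzyl‑cation scavenger cleaves both aryl benzyl ethers at −78 °C without reducing or isomerizing the conjugated alkene, opening the lactone or cleaving the methyl ethers.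

## Compound list

1 | 4‑(benzyloxy)‑3,5‑dimethoxybenzaldehyde | COc1cc(C=O)cc(OC)c1OCc1ccccc1 | starting material
2 | dimethyl succinate | COC(=O)CCC(=O)OC | starting material
3 | methyl 2‑[4‑(benzyloxy)‑3,5‑dimethoxyphenyl]‑5‑oxotetrahydrofuran‑3‑carboxylate (Stobbe lactone, mixture of stereoisomers) | COC(=O)C1CC(=O)OC1c1cc(OC)c(OCc2ccccc2)c(OC)c1 | intermediate
4 | (3E)‑4‑[4‑(benzyloxy)‑3,5‑dimethoxyphenyl]‑3‑(methoxycarbonyl)but‑3‑enoic acid | COC(=O)/C(CC(=O)O)=C/c1cc(OC)c(OCc2ccccc2)c(OC)c1 | intermediate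
5 | (R)‑4‑benzyl‑1,3‑oxazolidin‑2‑one | O=C1N[C@H](Cc2ccccc2)CO1 | starting material
6 | (3E)‑4‑[4‑(benzyloxy)‑3,5‑dimethoxyphenyl]‑3‑(methoxycarbonyl)but‑3‑enoic pivalic anhydride (mixed pivalic anhydride) | COC(=O)/C(CC(=O)OC(=O)C(C)(C)C)=C/c1cc(OC)c(OCc2ccccc2)c(OC)c1 | intermediate
7 | methyl (2E)‑2‑[4‑(benzyloxy)‑3,5‑dimethoxybenzylidene]‑4‑[(4R)‑4‑benzyl‑2‑oxo‑1,3‑oxazolidin‑3‑yl]‑4‑oxobutanoate | COC(=O)/C(CC(=O)N1[C@H](Cc2ccccc2)COC1=O)=C/c1cc(OC)c(OCc2ccccc2)c(OC)c1 | intermediate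
8 | [4‑(benzyloxy)‑3‑methoxyphenyl]methanol | COc1cc(CO)ccc1OCc1ccccc1 | starting material
9 | 1‑(benzyloxy)‑4‑(bromomethyl)‑2‑methoxybenzene | COc1cc(CBr)ccc1OCc1ccccc1 | intermediate
10 | sodium (1Z,3E)‑1‑[(4R)‑4‑benzyl‑2‑oxo‑1,3‑oxazolidin‑3‑yl]‑4‑[4‑(benzyloxy)‑3,5‑dimethoxyphenyl]‑3‑(methoxycarbonyl)buta‑1,3‑dien‑1‑olate ((Z)‑enolate) | COC(=O)/C(=C/c1cc(OC)c(OCc2ccccc2)c(OC)c1)/C=C(\[O-])N1[C@H](Cc2ccccc2)COC1=O.[Na+] | intermediate
11 | methyl (2E,3R)‑2‑[4‑(benzyloxy)‑3,5‑dimethoxybenzylidene]‑3‑[4‑(benzyloxy)‑3‑methoxybenzyl]‑4‑[(4R)‑4‑benzyl‑2‑oxo‑1,3‑oxazolidin‑3‑yl]‑4‑oxobutanoate | COc1cc(C[C@@H](C(=O)N2[C@H](Cc3ccccc3)COC2=O)/C(C(=O)OC)=C\c2cc(OC)c(OCc3ccccc3)c(OC)c2)ccc1OCc1ccccc1 | intermediate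
12 | (2E,3R)‑2‑[4‑(benzyloxy)‑3,5‑dimethoxybenzylidene]‑3‑[4‑(benzyloxy)‑3‑methoxybenzyl]butane‑1,4‑diol | COc1cc(C[C@@H](CO)/C(CO)=C\c2cc(OC)c(OCc3ccccc3)c(OC)c2)ccc1OCc1ccccc1 | intermediate
13 | (2E,3R)‑2‑[4‑(benzyloxy)‑3,5‑dimethoxybenzylidene]‑3‑[4‑(benzyloxy)‑3‑methoxybenzyl]‑4‑hydroxybutanal (hydroxy enal) | COc1cc(C[C@@H](CO)/C(C=O)=C\c2cc(OC)c(OCc3ccccc3)c(OC)c2)ccc1OCc1ccccc1 | intermediate
14 | (3E,4R)‑3‑[4‑(benzyloxy)‑3,5‑dimethoxybenzylidene]‑4‑[4‑(benzyloxy)‑3‑methoxybenzyl]tetrahydrofuran‑2‑ol (lactol, both anomers) | COc1cc(C[C@H]2COC(O)/C2=C/c2cc(OC)c(OCc3ccccc3)c(OC)c2)ccc1OCc1ccccc1 | intermediate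
15 | (3E,4R)‑3‑[4‑(benzyloxy)‑3,5‑dimethoxybenzylidene]‑4‑[4‑(benzyloxy)‑3‑methoxybenzyl]dihydrofuran‑2(3H)‑one | COc1cc(C[C@H]2COC(=O)/C2=C/c2cc(OC)c(OCc3ccccc3)c(OC)c2)ccc1OCc1ccccc1 | intermediate
16 | (3E,4R)‑3‑(4‑hydroxy‑3,5‑dimethoxybenzylidene)‑4‑(4‑hydroxy‑3‑methoxybenzyl)dihydrofuran‑2(3H)‑one (CNP0351244.1) | COc1cc(C[C@H]2COC(=O)/C2=C/c2cc(OC)c(O)c(OC)c2)ccc1O | target

## Step count and risks

Total step count: 7. Longest linear sequence: 6 (steps 1, 2, 4, 5, 6, 7); step 3 is a one‑step side branch.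

**Step 4 (alkylation of the dienolate).** The risks are γ‑attack at the benzylic carbon, erosion of the arylidene geometry, or low facial selectivity. The fallback sets out from 4 and comes back at 12, and sets the stereocenter by hydrogenation instead of alkylation. Acid 4 is esterified (MeOH, cat. H2SO4) to dimethyl (2E)‑2‑[4‑(benzyloxy)‑3,5‑dimethoxybenzylidene]butanedioate F1. A second Stobbe condensation of F1 with commercial 4‑(benzyloxy)‑3‑methoxybenzaldehyde (NaOMe, MeOH, reflux) gives (2E,3E)‑2‑[4‑(benzyloxy)‑3,5‑dimethoxybenzylidene]‑3‑[4‑(benzyloxy)‑3‑methoxybenzylidene]‑4‑methoxy‑4‑oxobutanoic acid F2, whose free carboxyl sits on the syringylidene carbon. Carboxylate‑directed asymmetric hydrogenation ([Rh(cod)((S,S)‑Et‑DuPhos)]BF4, H2, MeOH; the ligand antipode if the sense proves opposite) should saturate only the itaconate‑type vanillylidene C=C and leave the α‑carboxy cinnamate‑type C=C. This gives (2E,3R)‑2‑[4‑(benzyloxy)‑3,5‑dimethoxybenzylidene]‑3‑[4‑(benzyloxy)‑3‑methoxybenzyl]‑4‑methoxy‑4‑oxobutanoic acid F3. LiAlH4 reduction of both carbonyl groups of F3 rejoins the route at diol 12.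

**Step 5 (LiAlH4 reduction).** The risks are conjugate reduction of the enoate, or of a lactone formed in passing, and endocyclic opening of the hindered imide. The fallback sets out from 11 and comes back at 12. The auxiliary is first removed by transesterification with MeOMgBr (MeOH/CH2Cl2, 0 °C) to give dimethyl (2E,3R)‑2‑[4‑(benzyloxy)‑3,5‑dimethoxybenzylidene]‑3‑[4‑(benzyloxy)‑3‑methoxybenzyl]butanedioate F4. The strictly 1,2‑selective hydride i‑Bu2AlH (CH2Cl2, −78 °C) then reduces both esters of F4 to diol 12.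

**Step 6 (oxidative lactonization).** The risks are stalling at lactol 14, batch‑dependent MnO2 activity, or over‑oxidation of the electron‑rich styrene. The fallback sets out from 11 and comes back at 15, and closes the ring at the ester oxidation level with no oxidation. LiBH4/MeOH (THF, 0 °C) cleaves only the imide and gives methyl (2E,3R)‑2‑[4‑(benzyloxy)‑3,5‑dimethoxybenzylidene]‑3‑[4‑(benzyloxy)‑3‑methoxybenzyl]‑4‑hydroxybutanoate F5. Intramolecular transesterification of F5 (cat. TsOH, CH2Cl2) gives lactone 15.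

## Further compounds

F1 | step 4 | dimethyl (2E)‑2‑[4‑(benzyloxy)‑3,5‑dimethoxybenzylidene]butanedioate | COC(=O)/C(CC(=O)OC)=C/c1cc(OC)c(OCc2ccccc2)c(OC)c1
F2 | step 4 | (2E,3E)‑2‑[4‑(benzyloxy)‑3,5‑dimethoxybenzylidene]‑3‑[4‑(benzyloxy)‑3‑methoxybenzylidene]‑4‑methoxy‑4‑oxobutanoic acid | COC(=O)/C(=C/c1ccc(OCc2ccccc2)c(OC)c1)/C(C(=O)O)=C\c1cc(OC)c(OCc2ccccc2)c(OC)c1
F3 | step 4 | (2E,3R)‑2‑[4‑(benzyloxy)‑3,5‑dimethoxybenzylidene]‑3‑[4‑(benzyloxy)‑3‑methoxybenzyl]‑4‑methoxy‑4‑oxobutanoic acid | COc1cc(C[C@@H](C(=O)OC)/C(C(=O)O)=C\c2cc(OC)c(OCc3ccccc3)c(OC)c2)ccc1OCc1ccccc1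
F4 | step 5 | dimethyl (2E,3R)‑2‑[4‑(benzyloxy)‑3,5‑dimethoxybenzylidene]‑3‑[4‑(benzyloxy)‑3‑methoxybenzyl]butanedioate | COc1cc(C[C@@H](C(=O)OC)/C(C(=O)OC)=C\c2cc(OC)c(OCc3ccccc3)c(OC)c2)ccc1OCc1ccccc1
F5 | step 6 | methyl (2E,3R)‑2‑[4‑(benzyloxy)‑3,5‑dimethoxybenzylidene]‑3‑[4‑(benzyloxy)‑3‑methoxybenzyl]‑4‑hydroxybutanoate | COc1cc(C[C@@H](CO)/C(C(=O)OC)=C\c2cc(OC)c(OCc3ccccc3)c(OC)c2)ccc1OCc1ccccc1
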